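The leftover here can be reckoned before the run: 0.300 M of solid reagent stands against 0.10 M of substrate, the limiting reagent, and even two coupling partner per substrate asks for 0.200 M, so the flask holds more solid than the substrate can call for.

substrate 0.10 M (fed, over 15 min); solid reagent 0.300 M; time 30 min; the fed solution adds 0.20 times the starting volume

    substrate + coupling partner ⇌ target (K1 = 10 /M, k1 = 0.68 /M/min)
    substrate + 2 coupling partner → side product A (k2 = 3.0 /M²/min)
    solid reagent ⇌ coupling partner, rate k3*(cs3 - [coupling partner]) while solid is left; crystals form when [coupling partner] > cs3 (cs3 = 32 mM, k3 = 0.33 /min)
    substrate + target → side product B (k4 = 2.0 /M/min)

1. how much of the substrate has reacted by 30 min
2. how much target there is at 30 min, in percent of the substrate charged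
3. how much side product B there is at 30 min, in percent of the substrate charged

- in percentages every species weighs as the substrate in it: one side product B counts as two
- a doubled species enters its step squared and goes two at a time
- charges are per starting volume, the dose included; the dosed solution carries all of it
- as a solid, counted per litre of solution: solid reagent
- at the start none of the solid reagent is in solution
- run time (flask): 30 min

Two chemists argue over what [target] does in this flask. The first treats the first step as an equilibrium. With the whole charge in the final volume, [substrate] is 83.3 mM, and with [coupling partner] at its solubility of 32 mM, the equilibrium constant gives [target] = 26.7 mM, or 32.0% of the charge.

The second answers that target also reacts with substrate. At that [substrate] this loss runs at 0.167 /min per unit of target, faster than the 0.0680 /min of the way back. 34.0 mM is the [substrate] at which the two losses are equal, the crossing concentration.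

Balancing formation against both losses (a quasi-steady state), my own reckoning divides the first chemist's figure by one plus [substrate] over the crossing concentration. That gives 7.73 mM, or 9.27% of the charge. It takes both concentrations at their highest, so I hold it as a high estimate, and my reckoning stops there.

The forecast takes the second side: 45% converted, 7% target and 33% side product B, with target held low “because it is lost through reversal and reaction with substrate”. Its target figure is lower than my high estimate.

The simulation gives 43.0% converted, 7.11% target and 31.9% side product B, so the forecast holds and the second chemist has it. At 30.0 min the flask still has [substrate] of 47.5 mM, higher than the crossing, with [coupling partner] at 0.0293 M. The rule then gives 5.81 mM target, 6.98% of the charge. The neighbour flask charged with 0.025 M of substrate ends at [substrate] of 13.9 mM, lower than the crossing, and there the way back, at 0.0680 /min, is faster than the loss to substrate, at 0.0278 /min: that is the region left to the first chemist's view. There the rule gives 3.09 mM, or 14.8% of its charge, and that neighbour holds 14.1% target.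

The constants used here were set for the occasion; no experiment stands behind them.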